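**Retrosynthetic overview**
1. Target 24 ⇐ ester 23 (C15 silyl ether, C3 masked as the methyl ketal of the 3,10-hemiketal) ⇐ C8 ketone 20, by catalyst-controlled reduction and acylation with (R)-2-methylbutanoic acid.
2. Ten-membered ring ⇐ alkoxy-radical scission of a temporary C3–C8 bond in tetracycle 18. The C3 carbonyl and the C8 oxygen are 1,6 across the macrocycle through the (Z)-C4=C5 alkene, C6 and C7, so they can be adjacent carbons of a cyclohexene (ring A, C3–C8), which carries the cis alkene and the cis lactone.
3. Key step: the C8–C9 bond closes ring B (C8, C9, C10, C1, C2, C3) by Prins attack of a 3-methylbut-3-enyl chain on the C8 ketone of α-hydroxy ketone 15, and the C10 cation is caught by the C3 oxygen. This uses the 1,4-relation of C3=O and C10–OH (the latent 3,10-hemiketal) to set C10 and to arm the C3–C8 bond for scission.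
4. Ring A ⇐ dearomatization of 2-hydroxy-5-methoxybenzaldehyde 1 to a quinone monoketal: its six ring carbons are C3–C8 and its three oxygens become the oxygens on C3, C6 and C15. A rhodium-catalysed asymmetric 2-propenyl addition sets C7, from which C3, C6, C10 and C8 are relayed.
5. Ring order: ring A (from the arene) → lactone ring (C6, C7, C11, C12, O) → ring B with the oxygen bridge (key step) → ten-membered ring (scission of the bond shared by rings A and B).

Key step: step 13

Remark: locants C1–C15 are those of the germacrane skeleton of the target (C3 ketone, C4=C5, C6 lactone O–CH, C7 ring-fusion CH, C8 ester carbinol, C10 tertiary carbinol, C11–C13 lactone C(=CH2)C=O, C14 methyl on C10, C15 CH2OH on C4).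
Remark: the target is taken as drawn, with an (R)-2-methylbutanoate and the open 3-oxo-10-hydroxy form; the cyclic 3,10-hemiketal is its ring-chain tautomer and the last step would deliver the two in equilibrium.

Step 1
Reactants: 1 2-hydroxy-5-methoxybenzaldehyde
Product: 2 2-(hydroxymethyl)-4-methoxyphenol
Conditions: NaBH4, MeOH, 0 °C
Reagents that add atoms: none
Why: Borohydride reduction of the aryl aldehyde gives the benzylic alcohol that becomes C15–OH, and no stereocenter is formed.

Step 2
Reactants: 2 2-(hydroxymethyl)-4-methoxyphenol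
Product: 3 2-(hydroxymethyl)-4,4-dimethoxycyclohexa-2,5-dien-1-one
Conditions: PhI(OAc)2, MeOH, 0 °C
Reagents that add atoms: methanol, CO
Why: Oxidative dearomatization of a para-methoxyphenol with a trivalent iodine reagent in methanol gives the quinone monoketal, which turns the arene into ring A with the C3 carbonyl free and the C6 carbonyl masked.

Step 3
Reactants: 3 2-(hydroxymethyl)-4,4-dimethoxycyclohexa-2,5-dien-1-one
Product: 4 silyl ether of 3
Conditions: TBDPSCl, imidazole, CH2Cl2, 0 → 25 °C
Reagents that add atoms: tert-butyl(chloro)diphenylsilane, CC(C)(C)[Si](Cl)(c1ccccc1)c1ccccc1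
Why: Silylation of the only free hydroxyl protects C15–OH with a group that should survive the bases, hydrides, Lewis acids and oxidants used later.

Step 4
Reactants: 4 silyl ether of 3; 5 potassium trifluoro(prop-1-en-2-yl)borate
Product: 6 (7S)-2-propenyl enone
Conditions: [Rh(cod)2]BF4 (cat.), (S)-BINAP, Et3N, toluene/H2O, 25 °C
Reagents that add atoms: potassium trifluoro(prop-1-en-2-yl)borate 5, [K+].C=C(C)[B-](F)(F)F
Why: Rhodium-catalysed asymmetric conjugate addition of an alkenyltrifluoroborate to a quinone monoketal has close precedent, should occur at the enone arm that lacks an α-substituent (C7), and with (S)-BINAP should set C7 as S by the face selection usual for cyclic enones (the ligand antipode would be used if the sense proved opposite).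

Step 5
Reactants: 6 (7S)-2-propenyl enone
Product: 7 (7S)-allylic chloride
Conditions: Ca(OCl)2, CO2 (dry ice), CH2Cl2/H2O, 0 °C
Reagents that add atoms: calcium hypochlorite, [Ca+2].[O-]Cl.[O-]Cl
Why: Ene-type allylic chlorination by hypochlorous acid is selective for the electron-rich 1,1-disubstituted alkene over the enone and gives the 2-(chloromethyl)vinyl group, so that C12 is functionalized while C7 is untouched.

Step 6
Reactants: 7 (7S)-allylic chloride
Product: 8 (7S)-enal
Conditions: NMO, MeCN, 25 °C
Reagents that add atoms: 4-methylmorpholine N-oxide, C[N+]1([O-])CCOCC1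
Why: Kornblum-type oxidation of the allylic chloride by an amine N-oxide (substitution, then elimination) gives the 2-substituted acrolein under neutral conditions that spare the ketal and the enone.

Step 7
Reactants: 8 (7S)-enal
Product: 9 (7S)-acrylic acid
Conditions: NaClO2, NaH2PO4, 2-methylbut-2-ene, t-BuOH/H2O, 0 °C
Reagents that add atoms: sodium chlorite, [Na+].[O-]Cl=O
Why: Pinnick oxidation brings C12 to the lactone oxidation level without touching the alkenes, the added alkene scavenging hypochlorous acid.

Step 8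
Reactants: 9 (7S)-acrylic acid
Product: 10 (7S)-C8 spiro-dithiane
Conditions: LiN(SiMe3)2 (3.2 equiv), THF, −78 °C; TsS(CH2)3STs, −78 → 0 °C; aq. NH4Cl
Reagents that add atoms: propane-1,3-diyl bis(4-methylbenzenethiosulfonate), Cc1ccc(cc1)S(=O)(=O)SCCCSS(=O)(=O)c1ccc(C)cc1
Why: Double sulfenylation of the only enolizable position (C8) of the enolate installs the C8 carbonyl in a masked form that is not a stereocenter and makes the C3 ketone non-enolizable.

Step 9
Reactants: 10 (7S)-C8 spiro-dithiane; 11 4-bromo-2-methylbut-1-ene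
Product: 12 (3R,7S)-tertiary alcohol
Conditions: Mg, THF, 25 °C (Grignard reagent from 11); then 10, THF, −78 → −20 °C; aq. NH4Cl
Reagents that add atoms: (3-methylbut-3-en-1-yl)magnesium bromide made in the flask from 11, C=C(C)CC[Mg]Br
Why: Grignard 1,2-addition to the non-enolizable enone carbonyl installs C2, C1, C10, C14 and C9, and the reagent should approach C3 from the face opposite the C7 side chain (1,3-related to it and pushed axial by the dithiane, which itself does not bias either face), so that the C3 oxygen ends cis to that side chain (3R).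

Step 10
Reactants: 12 (3R,7S)-tertiary alcohol
Product: 13 (3R,7S)-C6 ketone
Conditions: PPTS, acetone/H2O, 25 °C
Reagents that add atoms: water, O
Why: Mild acid hydrolysis cleaves the allylic dimethyl ketal much faster than the dithiane or the silyl ether, and it frees the C6 ketone only after C3 has become sp3, so that no enedione able to aromatize can form.

Step 11
Reactants: 13 (3R,7S)-C6 ketone
Product: 14 (3R,6S,7S)-cis-lactone
Conditions: LiBH(s-Bu)3 (L-Selectride), THF, −78 °C; then 1 M HCl to pH 3, 25 °C
Reagents that add atoms: none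
Why: 1,2-Reduction of the β,β-disubstituted enone by a bulky hydride from the face opposite the adjacent C7 substituent should give the C6 alcohol cis to it (6S), which lactonizes on acidification to the cis-fused α-methylene-γ-butyrolactone.

Step 12
Reactants: 14 (3R,6S,7S)-cis-lactone
Product: 15 (3R,6S,7S)-α-hydroxy ketone
Conditions: PhI(OCOCF3)2, MeCN/H2O, 0 °C
Reagents that add atoms: water, O
Why: Oxidative hydrolysis of the dithiane by a trivalent iodine reagent frees the C8 ketone under conditions that should leave the alkenes, the lactone and the silyl ether intact.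

Step 13
Reactants: 15 (3R,6S,7S)-α-hydroxy ketone
Product: 18 oxygen-bridged tetracyclic alcohol (3R,6S,7S,8S,10R), via silyl ether 16 (not isolated), via bridged silyl ether 17 (not isolated)
Conditions: TMSOTf (2.2 equiv), 2,6-di-tert-butyl-4-methylpyridine, CH2Cl2, −78 → −30 °C; then citric acid, MeOH, 0 °C
Reagents that add atoms: none
Why: Proposed new method: the C3 hydroxyl is silylated in the flask, TMSOTf then activates the C8 ketone, the terminal alkene carbon C9 attacks it (Prins cyclization) and the tertiary C10 cation is captured by the C3 silyl ether oxygen with transfer of the silyl group, so that one operation forms the C8–C9 bond, the C10–O bond and the 7-oxanorbornane of 17. The closest known reaction types are Lewis acid-promoted carbonyl-ene and Prins cyclizations of ketones that carry a 3-methylbut-3-enyl chain, Prins cyclizations terminated by silyl ethers and the acid-catalysed closure of 4-hydroxycyclohexyl cations to 1,4-cineole-type ethers; their union on an α-silyloxy ketone has not been shown. Ring B (C8, C9, C10, C1, C2, C3) closes 6-exo-trig at the carbonyl and 6-endo-trig at the alkene as Markovnikov polarization requires, and the oxygen bridge closes by 1,4-capture across a boat of ring B to give the five-membered O–C3–C2–C1–C10 ring. The tether lets C9 reach only the carbonyl face on the side of the chain (cis fusion, C8 S, a centre that is erased in step 14), and the bridge can form only on the face of the C3 oxygen, so that C10 (R) is dictated by C3 and through step 9 by C7. The step needs carbonyl activation to outrun proton-mediated addition of the C3 oxygen to the alkene and enol silylation toward C7 (which would expel the lactone oxygen); the capped hydroxyl, the proton-free medium with a hindered pyridine and the low temperature are chosen for this, and the electron-poor C11=C13 and C4=C5 alkenes cannot act as nucleophiles. Mild acidic methanolysis on work-up then frees only the tertiary C8 silyl ether.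

Step 14
Reactants: 18 oxygen-bridged tetracyclic alcohol
Product: 20 ten-membered methyl ketal (3S,4Z,6S,7S,10R), via acetoxy ketal 19 (not isolated)
Conditions: PhI(OAc)2, I2, CH2Cl2, visible light, 25 °C; then MeOH, PPTS, 25 °C
Reagents that add atoms: methanol, CO
Why: Hypoiodite-mediated alkoxy-radical β-fragmentation with oxidative termination, known for ring-fusion tertiary alcohols that open to ten-membered ketones, should cleave the C3–C8 bond because this gives the tertiary α-alkoxy allylic C3 radical and relieves the strain of the oxygen-bridged bicycle; the radical is oxidized to the oxocarbenium ion, trapped as acetate 19 and exchanged to the methyl ketal, whose C3 configuration (C4 cis to C9 on the oxolane ring) is the only one the bridged ten-membered ring allows.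

Step 15
Reactants: 20 ten-membered methyl ketal
Product: 21 (8R)-alcohol
Conditions: (S)-2-methyl-CBS-oxazaborolidine (0.5 equiv), catecholborane, toluene, −78 °C; MeOH
Reagents that add atoms: none
Why: Corey–Bakshi–Shibata reduction is chemoselective for the only free ketone (C3 is masked and the lactone is inert), and the (S)-catalyst should deliver hydride with the branched C7 side as the large group, which corresponds to 8R.

Step 16
Reactants: 21 (8R)-alcohol; 22 (R)-2-methylbutanoic acid
Product: 23 (8R)-2-methylbutanoate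
Conditions: EDC·HCl, DMAP, CH2Cl2, 0 → 25 °C
Reagents that add atoms: (R)-2-methylbutanoic acid 22, CC[C@@H](C)C(=O)O
Why: Steglich esterification of the secondary C8 alcohol, run cold to avoid epimerization of the α-branched acid, installs the ester while the tertiary C10 oxygen is still tied in the ketal.

Step 17
Reactants: 23 (8R)-2-methylbutanoate
Product: 24 target
Conditions: HF·pyridine, THF, 0 → 25 °C; then H2O
Reagents that add atoms: water, O
Why: Fluoride cleaves the primary silyl ether and the acidic medium ionizes the cyclic methyl ketal to an allyl-stabilized oxocarbenium ion that water converts to the 3,10-hemiketal, the ring-chain tautomer of the 3-oxo-10-hydroxy target, without touching the lactone, the ester or any stereocenter.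

**Compound list**
1 | 2-hydroxy-5-methoxybenzaldehyde | COc1ccc(O)c(C=O)c1 | starting material
2 | 2-(hydroxymethyl)-4-methoxyphenol | COc1ccc(O)c(CO)c1 | intermediate
3 | 2-(hydroxymethyl)-4,4-dimethoxycyclohexa-2,5-dien-1-one | O=C1C=CC(OC)(OC)C=C1CO | intermediate
4 | 2-[(tert-butyldiphenylsilyloxy)methyl]-4,4-dimethoxycyclohexa-2,5-dien-1-one | O=C1C=CC(OC)(OC)C=C1CO[Si](c2ccccc2)(c2ccccc2)C(C)(C)C | intermediate
5 | potassium trifluoro(prop-1-en-2-yl)borate | [K+].C=C(C)[B-](F)(F)F | starting material
6 | (5S)-2-[(tert-butyldiphenylsilyloxy)methyl]-4,4-dimethoxy-5-(prop-1-en-2-yl)cyclohex-2-en-1-one | O=C1C[C@@H](C(C)=C)C(OC)(OC)C=C1CO[Si](c2ccccc2)(c2ccccc2)C(C)(C)C | intermediate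
7 | (5S)-2-[(tert-butyldiphenylsilyloxy)methyl]-5-(3-chloroprop-1-en-2-yl)-4,4-dimethoxycyclohex-2-en-1-one | O=C1C[C@@H](C(CCl)=C)C(OC)(OC)C=C1CO[Si](c2ccccc2)(c2ccccc2)C(C)(C)C | intermediate
8 | 2-[(1S)-4-[(tert-butyldiphenylsilyloxy)methyl]-2,2-dimethoxy-5-oxocyclohex-3-en-1-yl]prop-2-enal | O=C1C[C@@H](C(C=O)=C)C(OC)(OC)C=C1CO[Si](c2ccccc2)(c2ccccc2)C(C)(C)C | intermediate
9 | 2-[(1S)-4-[(tert-butyldiphenylsilyloxy)methyl]-2,2-dimethoxy-5-oxocyclohex-3-en-1-yl]prop-2-enoic acid | O=C1C[C@@H](C(=C)C(=O)O)C(OC)(OC)C=C1CO[Si](c2ccccc2)(c2ccccc2)C(C)(C)C | intermediate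
10 | 2-[(1S)-4-[(tert-butyldiphenylsilyloxy)methyl]-2,2-dimethoxy-5-oxo-6,6-(propane-1,3-diyldisulfanediyl)cyclohex-3-en-1-yl]prop-2-enoic acid (spiro-1,3-dithiane at C8) | O=C1C2(SCCCS2)[C@@H](C(=C)C(=O)O)C(OC)(OC)C=C1CO[Si](c3ccccc3)(c3ccccc3)C(C)(C)C | intermediate
11 | 4-bromo-2-methylbut-1-ene | C=C(C)CCBr | starting material
12 | 2-[(1S,5R)-4-[(tert-butyldiphenylsilyloxy)methyl]-5-hydroxy-2,2-dimethoxy-5-(3-methylbut-3-en-1-yl)-6,6-(propane-1,3-diyldisulfanediyl)cyclohex-3-en-1-yl]prop-2-enoic acid | C=C(C)CC[C@@]1(O)C(CO[Si](c2ccccc2)(c2ccccc2)C(C)(C)C)=CC(OC)(OC)[C@H](C(=C)C(=O)O)C13SCCCS3 | intermediate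
13 | 2-[(1S,5R)-4-[(tert-butyldiphenylsilyloxy)methyl]-5-hydroxy-5-(3-methylbut-3-en-1-yl)-2-oxo-6,6-(propane-1,3-diyldisulfanediyl)cyclohex-3-en-1-yl]prop-2-enoic acid | C=C(C)CC[C@@]1(O)C(CO[Si](c2ccccc2)(c2ccccc2)C(C)(C)C)=CC(=O)[C@H](C(=C)C(=O)O)C13SCCCS3 | intermediate
14 | (3aS,5R,7aS)-6-[(tert-butyldiphenylsilyloxy)methyl]-5-hydroxy-3-methylidene-5-(3-methylbut-3-en-1-yl)-4,4-(propane-1,3-diyldisulfanediyl)-3a,4,5,7a-tetrahydro-1-benzofuran-2(3H)-one | C=C(C)CC[C@@]1(O)C(CO[Si](c2ccccc2)(c2ccccc2)C(C)(C)C)=C[C@@H]2OC(=O)C(=C)[C@@H]2C13SCCCS3 | intermediate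
15 | (3aS,5R,7aS)-6-[(tert-butyldiphenylsilyloxy)methyl]-5-hydroxy-3-methylidene-5-(3-methylbut-3-en-1-yl)-3a,7a-dihydro-1-benzofuran-2,4(3H,5H)-dione | C=C(C)CC[C@@]1(O)C(CO[Si](c2ccccc2)(c2ccccc2)C(C)(C)C)=C[C@@H]2OC(=O)C(=C)[C@@H]2C1=O | intermediate
16 | trimethylsilyl ether of 15 at the C3 oxygen | C=C(C)CC[C@@]1(O[Si](C)(C)C)C(CO[Si](c2ccccc2)(c2ccccc2)C(C)(C)C)=C[C@@H]2OC(=O)C(=C)[C@@H]2C1=O | intermediate
17 | trimethylsilyl ether of 18 at the C8 oxygen | C[C@]12CC[C@@]3(O1)C(CO[Si](c5ccccc5)(c5ccccc5)C(C)(C)C)=C[C@@H]4OC(=O)C(=C)[C@@H]4[C@@]3(O[Si](C)(C)C)C2 | intermediate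
18 | (3R,6S,7S,8S,10R)-15-(tert-butyldiphenylsilyloxy)-3,10-epoxy-8-hydroxy-3,8-cyclogermacra-4,11(13)-dien-12,6-olide (ring A cis-fused to the lactone at C6–C7 and to ring B at C3–C8, oxygen bridge C3–O–C10) | C[C@]12CC[C@@]3(O1)C(CO[Si](c5ccccc5)(c5ccccc5)C(C)(C)C)=C[C@@H]4OC(=O)C(=C)[C@@H]4[C@@]3(O)C2 | intermediate
19 | (3R,4Z,6S,7S,10R)-3-acetoxy-15-(tert-butyldiphenylsilyloxy)-3,10-epoxy-8-oxogermacra-4,11(13)-dien-12,6-olide | C[C@]12CC[C@](OC(C)=O)(O1)/C(CO[Si](c4ccccc4)(c4ccccc4)C(C)(C)C)=C\[C@@H]3OC(=O)C(=C)[C@@H]3C(=O)C2 | intermediate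
20 | (3S,4Z,6S,7S,10R)-15-(tert-butyldiphenylsilyloxy)-3,10-epoxy-3-methoxy-8-oxogermacra-4,11(13)-dien-12,6-olide | C[C@]12CC[C@](OC)(O1)/C(CO[Si](c4ccccc4)(c4ccccc4)C(C)(C)C)=C\[C@@H]3OC(=O)C(=C)[C@@H]3C(=O)C2 | intermediate
21 | (3S,4Z,6S,7R,8R,10R)-15-(tert-butyldiphenylsilyloxy)-3,10-epoxy-8-hydroxy-3-methoxygermacra-4,11(13)-dien-12,6-olide | C[C@]12CC[C@](OC)(O1)/C(CO[Si](c4ccccc4)(c4ccccc4)C(C)(C)C)=C\[C@@H]3OC(=O)C(=C)[C@@H]3[C@H](O)C2 | intermediate
22 | (R)-2-methylbutanoic acid | CC[C@@H](C)C(=O)O | starting material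
23 | (3S,4Z,6S,7R,8R,10R)-15-(tert-butyldiphenylsilyloxy)-3,10-epoxy-3-methoxy-8-[(2R)-2-methylbutanoyloxy]germacra-4,11(13)-dien-12,6-olide | C[C@]12CC[C@](OC)(O1)/C(CO[Si](c4ccccc4)(c4ccccc4)C(C)(C)C)=C\[C@@H]3OC(=O)C(=C)[C@@H]3[C@H](OC(=O)[C@H](C)CC)C2 | intermediate
24 | (4Z,6S,7R,8R,10R)-10,15-dihydroxy-8-[(2R)-2-methylbutanoyloxy]-3-oxogermacra-4,11(13)-dien-12,6-olide | C=C1C(=O)O[C@H]2/C=C(/CO)C(=O)CC[C@@](C)(O)C[C@@H](OC(=O)[C@H](C)CC)[C@@H]12 | target

Total step count: 17. Longest linear sequence: 17 steps (1 → 24); compounds 5, 11 and 22 are bought.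

**Steps most likely to fail**

Step 13 (the labelled step). The C3 oxygen may add to the alkene under adventitious proton catalysis before the C8–C9 bond forms, which would give a dead-end spiro ether. The C8 ketone may be enol-silylated toward C7 and lose the lactone oxygen by β-elimination. The cascade may also stop after proton loss from the C10 cation. The fallback uses known chemistry, sets out from 15 and comes back at 18. Me2AlCl (CH2Cl2, −78 → −20 °C) chelates the α-hydroxy ketone and should promote an intramolecular carbonyl-ene reaction that closes the same C8–C9 bond and gives the cis-fused homoallylic diol F1 with an exocyclic C10=C14 methylene. Oxymercuration with Hg(OCOCF3)2 (THF, 0 °C) should add the C3 hydroxyl, the only one that can reach C10, and give the bridged organomercurial F2. Bu3SnH then reduces F2 to 18.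

Step 14. The alkoxy radical may fragment toward C7 (an allyl radical next to the lactone) rather than toward C3. Acetyl hypoiodite may add to the C4=C5 alkene. The allyl oxocarbenium ion may be captured at C5. The fallback replaces radical scission by glycol cleavage, sets out from 15 and comes back at 20. The homoallylic diol F1 of the carbonyl-ene reaction is a cis-1,2-diol at C3/C8, and Pb(OAc)4 (benzene, 25 °C) should cleave it to the ten-membered 3,8-diketone F3. Methoxymercuration (Hg(OCOCF3)2, MeOH) should add the C3 carbonyl oxygen across the ring to C10 and give the organomercurial ketal F4, which Bu3SnH reduces to 20. On this path C10 is set by the conformation of the ten-membered ring and would have to be checked, and the β,γ-unsaturated C8 ketone of F3 must be kept from conjugating.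

Step 15. Facial selectivity may be poor or reversed if catalyst control is mismatched with the conformation of the bridged ten-membered ketone. The fallback sets out from 20 and comes back at 23. Substrate-controlled reduction (NaBH4, CeCl3, MeOH, −78 °C) is tried; if it gives the 8-epi alcohol F5, a Mitsunobu esterification with acid 22 (PPh3, DIAD, toluene) inverts C8 and gives 23 directly.

**Further compounds**
F1 | step 13 | (3R,6S,7S,8S)-15-(tert-butyldiphenylsilyloxy)-3,8-dihydroxy-3,8-cyclogermacra-4,10(14),11(13)-trien-12,6-olide | O[C@@]12CCC(=C)C[C@]1(O)[C@H]3C(=C)C(=O)O[C@H]3C=C2CO[Si](c4ccccc4)(c4ccccc4)C(C)(C)C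
F2 | step 13 | 14-(trifluoroacetoxymercurio) derivative of 18 | FC(F)(F)C(=O)O[Hg]C[C@]12CC[C@@]3(O1)C(CO[Si](c5ccccc5)(c5ccccc5)C(C)(C)C)=C[C@@H]4OC(=O)C(=C)[C@@H]4[C@@]3(O)C2
F3 | step 14 | (4Z,6S,7S)-15-(tert-butyldiphenylsilyloxy)-3,8-dioxogermacra-4,10(14),11(13)-trien-12,6-olide | C=C1CCC(=O)/C(CO[Si](c2ccccc2)(c2ccccc2)C(C)(C)C)=C\[C@@H]3OC(=O)C(=C)[C@@H]3C(=O)C1
F4 | step 14 | 14-(trifluoroacetoxymercurio) derivative of 20 | FC(F)(F)C(=O)O[Hg]C[C@]12CC[C@](OC)(O1)/C(CO[Si](c4ccccc4)(c4ccccc4)C(C)(C)C)=C\[C@@H]3OC(=O)C(=C)[C@@H]3C(=O)C2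
F5 | step 15 | (3S,4Z,6S,7R,8S,10R)-15-(tert-butyldiphenylsilyloxy)-3,10-epoxy-8-hydroxy-3-methoxygermacra-4,11(13)-dien-12,6-olide (8-epimer of 21) | C[C@]12CC[C@](OC)(O1)/C(CO[Si](c4ccccc4)(c4ccccc4)C(C)(C)C)=C\[C@@H]3OC(=O)C(=C)[C@@H]3[C@@H](O)C2
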